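Partner stands to substrate as 0.950 in the charge, and that ratio is where the reckoning starts.

    substrate → open intermediate (k1 = 0.020 s⁻¹)
    partner → second intermediate (k2 = 0.010 s⁻¹)
    open intermediate + second intermediate → target (k3 = 2.0 M⁻¹ s⁻¹)
    second intermediate + capture agent → trapped intermediate (k4 = 0.030 M⁻¹ s⁻¹)
    target ⇌ isomer of the product (K5 = 2.1, k5 = 0.021 s⁻¹)

| setting | ash | larch | alder | maple |
|---|---|---|---|---|
| substrate | 38 mM | 38 mM | 38 mM (fed, over 12.0 min) | 38 mM |
| partner | 36.1 mM (fed, over 12.0 min) | 36.1 mM | 36.1 mM | 36.1 mM |
| capture agent | 38.0 mM | 38.0 mM | 38.0 mM | 38.0 mM |
| time | 15 min | 15 min | 15 min |  |
| remark | all but partner at the start; partner goes in evenly over 12.0 min, the run ends at 15 min | everything together in a closed stirred flask, run for 15 min | all but substrate at the start; substrate goes in evenly over 12.0 min, the run ends at 15 min | one stirred flow tank at steady state, fed with the mixture as stated, mean residence time 15 min |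

- the stated concentrations are those of everything mixed, before any reaction; amounts are the same in each set-up
- the feed brings no volume worth counting
- run time (ash): 15 min

- order of the set-ups by the amount of open intermediate at the outlet or at the end, in percent of the substrate put in, highest first (ash / larch / alder / maple)
- amount of open intermediate at the outlet or at the end, in percent of the substrate put in, ash
- amount of open intermediate at the outlet or at the end, in percent of the substrate put in, larch
- amount of open intermediate at the outlet or at the end, in percent of the substrate put in, alder
- amount of open intermediate at the outlet or at the end, in percent of the substrate put in, maple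

We reckon larch by hand, in fractions of the substrate charge, with i for open intermediate.

1. Each second intermediate that pairs takes one open intermediate. What stays is therefore the gap, 0.0500, plus the fraction trapped by capture agent.

2. Second intermediate has two pseudo-first-order exits, and at full charge capture is the slower: 0.0684 min⁻¹ against 4.56 min⁻¹. Their ratio is the capture number 0.0150, a selectivity factor. Each open intermediate consumed costs cap/i trapped, so the cost grows as i falls. Integrated down from i of one, the trapped fraction is cap times the logarithm of the inverse of i.

3. Setting i to the gap gives 0.0949. Putting that back gives 0.0853, then 0.0869, which we commit to.

4. The weak link is the start at one. Substrate's half-life of 0.58 min is shorter than partner's 1.2 min, and k1 is twice k2. With x the partner left and y the partner gone, open intermediate is y(x + i), well below one early on. Integrating from x = 0.707, partner left at substrate's half-life, raises the logarithm from 2.44 to 2.89. Our estimate for larch then stands at 0.0933.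

Our reckoning stops at larch. The forecast gives alder > maple > ash > larch, with ash 13.8%, larch 9.6%, alder 28% and maple 20%, its larch a little above ours. Its ground is that “the set-up that holds second intermediate high for longest while open intermediate is scarce (alder, substrate fed slowly) loses most to capture and leaves the most open intermediate”.

The simulation gives alder > maple > ash > larch: ash 13.5%, larch 9.53%, alder 27.1%, maple 20.0%. The forecast holds on each count.

For alder this means that at 7.50 min open intermediate is 6.08% beside 9.50 mM of second intermediate, and with capture agent at 80.5% of its charge, cap/i scaled by that share is about 0.199. Alder ends with 8.46 mM trapped, 0.223 of the charge, and gap plus that is 0.273. Capture is part of the reason alder stands above larch: without it, larch minus alder goes from −18 percentage points to −2.5 points.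

With 9.0 mM of partner in the larch flask, the gap is 0.763 and the capture number adds 0.00406, giving 0.767. The computed value is 76.9%.

The numbers are made up; what happens was integrated by code.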